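The cyclohexene ring is numbered C1 (aroyl-bearing CH), C2 (CH2), C3 (=CH), C4 (=C carrying the 4-methylpent-3-enyl chain), C5 (CH2), C6 (phenyl-bearing CH). Everything rests on opening it at C2–C3: C2 is β to the aryl ketone and C3 is the unsubstituted end of the C3=C4 alkene. The precursor is an open-chain α-methylene aryl ketone whose chain ends in an alkenyl(trimethyl)silane. A Lewis acid lets the silicon-bearing C3 attack the exo-methylene C2; the β-silyl cation at C4 sheds silicon, so ring closure and placement of the double bond at C3=C4 happen in one operation from either alkene geometry. C6 comes from an asymmetric Michael addition to cardamonin; C1 is equilibrated to trans.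

Key step: step 7

Assumption: cardamonin is taken as a purchasable natural product; the sense of induction in step 3 is assigned by analogy with cinchona-thiourea additions to chalcones and would be corrected, if needed, with the pseudo-enantiomeric quinidine-derived catalyst. (TBS = tert-butyldimethylsilyl.)

Step 1
Reactants: 1 cardamonin, (E)-1-(2,4-dihydroxy-6-methoxyphenyl)-3-phenylprop-2-en-1-one; 2 tert-butyldimethylsilyl trifluoromethanesulfonate
Product: 3 (E)-1-[2,4-bis(TBS-oxy)-6-methoxyphenyl]-3-phenylprop-2-en-1-one
Conditions: TBSOTf (2.4 equiv), 2,6-lutidine, CH2Cl2, 0 °C to rt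
Reagents that add atoms: tert-butyldimethylsilyl trifluoromethanesulfonate, CC(C)(C)[Si](C)(C)OS(=O)(=O)C(F)(F)F
Why: Phenol silylation with a silyl triflate and a hindered pyridine base should cap both phenols, including the hydrogen-bonded ortho OH, so that no acidic OH meets the later titanium and aluminium reagents and the ortho oxygen cannot add to the later enone.

Step 2
Reactants: 4 allyl acetoacetate (prop-2-enyl 3-oxobutanoate); 5 prenyl bromide (1-bromo-3-methylbut-2-ene)
Product: 6 allyl 7-methyl-3-oxooct-6-enoate
Conditions: NaH, THF, 0 °C; n-BuLi, 0 °C; then 5, 0 °C to rt; 1 M HCl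
Reagents that add atoms: none
Why: γ-Alkylation of the acetoacetate dianion, in which the more basic terminal carbanion displaces bromide from the primary allylic carbon (SN2), should give the γ-prenylated β-ketoester.

Step 3
Reactants: 3 bis-TBS cardamonin; 6 allyl 7-methyl-3-oxooct-6-enoate
Product: 7 prop-2-enyl (3S)-5-[2,4-bis(TBS-oxy)-6-methoxyphenyl]-2-(5-methylhex-4-enoyl)-5-oxo-3-phenylpentanoate (epimer mixture at C2 of the pentanoate)
Conditions: 9-amino-9-deoxy-epi-quinine N-[3,5-bis(trifluoromethyl)phenyl]thiourea (10 mol %), PhMe, rt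
Reagents that add atoms: none
Why: In this organocatalytic asymmetric Michael addition of a β-ketoester to a chalcone, the thiourea binds the enone carbonyl and the quinuclidine delivers the enol to one face of the β-carbon, which should set the phenyl-bearing centre (later C6) as drawn, while the ester-bearing carbon forms as a mixture that step 4 erases.

Step 4
Reactants: 7 Michael adduct
Product: 9 (3R)-1-[2,4-bis(TBS-oxy)-6-methoxyphenyl]-9-methyl-3-phenyldec-8-ene-1,5-dione, via β-keto acid 8 (not isolated)
Conditions: Pd(PPh3)4 (3 mol %), morpholine (1.2 equiv), THF, rt to 40 °C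
Reagents that add atoms: none
Why: Tsuji–Trost deallylation (zerovalent palladium ionises the allyl ester, morpholine traps the allyl group) followed by loss of CO2 from the β-keto acid should give the 1,5-diketone under near-neutral conditions that leave the benzylic centre and the silyl ethers untouched.

Step 5
Reactants: 9 1,5-diketone; 10 (trimethylsilyl)methylmagnesium chloride
Product: 11 (3R)-1-[2,4-bis(TBS-oxy)-6-methoxyphenyl]-9-methyl-3-phenyl-5-[(trimethylsilyl)methylidene]dec-8-en-1-one (E/Z mixture at the silylated alkene)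
Conditions: Cp2TiCl2 (2 equiv) and Me3SiCH2MgCl (4 equiv), Et2O, 0 °C to rt, filter, switch to PhMe; then 9, 100 °C
Reagents that add atoms: (trimethylsilyl)methylmagnesium chloride, C[Si](C)(C)C[Mg]Cl
Why: In this Petasis-type olefination, thermolysis of Cp2Ti(CH2SiMe3)2 gives the non-basic alkylidene Cp2Ti=CHSiMe3, which should olefinate the unhindered dialkyl ketone in preference to the di-ortho-substituted aryl ketone and give the alkenylsilane as an E/Z mixture that needs no separation.

Step 6
Reactants: 11 alkenylsilane ketone; 12 paraformaldehyde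
Product: 13 (3S)-1-[2,4-bis(TBS-oxy)-6-methoxyphenyl]-9-methyl-2-methylidene-3-phenyl-5-[(trimethylsilyl)methylidene]dec-8-en-1-one
Conditions: (CH2O)n, i-Pr2NH·CF3CO2H (1 equiv), CF3CO2H (10 mol %), THF, reflux
Reagents that add atoms: formaldehyde (as paraformaldehyde), C=O
Why: Mannich-type α-methylenation (iminium condensation, then amine elimination) should act only at the CH2 next to the aroyl group, the one enolisable position of the remaining ketone, and give the exo-methylene enone without touching the stereocentre (its descriptor changes to S only through priority rules).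

Step 7
Reactants: 13 α-methylene ketone with alkenylsilane terminus
Product: 15 [2,4-bis(TBS-oxy)-6-methoxyphenyl][(1R,6R)-4-(4-methylpent-3-en-1-yl)-6-phenylcyclohex-3-en-1-yl]methanone, via C1-epimer mixture 14 (not isolated)
Conditions: EtAlCl2 (1.5 equiv), CH2Cl2, −78 to −20 °C; aq. NaHCO3; crude, DBU (0.3 equiv), PhMe, rt
Reagents that add atoms: none
Why: EtAlCl2 binds the ketone oxygen and makes the exo-methylene carbon C2 electrophilic; the silicon-bearing alkene carbon C3 attacks it through a chair-like six-membered transition state, giving an aluminium enolate at C1 and a tertiary C4 cation stabilised by the β C–Si bond, and chloride-assisted loss of Me3Si then places the double bond at C3=C4 only. The closest known reaction types are the Lewis acid-induced conjugate addition of an alkene to an enone and the alkenylsilane-terminated cation–olefin cyclisation (an intramolecular Hosomi–Sakurai-type ipso substitution). The ring closes in a 6-endo-trig mode with respect to the enone, and both carbons of the alkenylsilane end inside the new ring. The C–C bond formation creates no stereocentre: C6 is carried in from step 3, and C1, formed on protonation of the enolate, is steered to the trans (1R,6R) arrangement by DBU equilibration because aroyl and phenyl are then both equatorial. The step needs regiocontrol of the new alkene, which silicon should secure (the Z silane has its C–Si bond aligned with the cation at once, the E silane after ring inversion, so both should converge), and 1,4- over 1,2-attack, which the hindered di-ortho-substituted carbonyl carbon should secure. The side-chain alkene could reach C2 only through an eight-membered ring, and the alkylaluminium halide scavenges protons that would otherwise isomerise the product diene.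

Step 8
Reactants: 15 bis-TBS ketone
Product: 16 (2,4-dihydroxy-6-methoxyphenyl)[(1R,6R)-4-(4-methylpent-3-en-1-yl)-6-phenylcyclohex-3-en-1-yl]methanone (target)
Conditions: Bu4NF (2.5 equiv), AcOH (2.5 equiv), THF, 0 °C to rt
Reagents that add atoms: none
Why: Fluoride-induced cleavage of the two aryl silyl ethers under acetic acid buffering should free both phenols without disturbing the ketone α-centre, the two trisubstituted alkenes or the methyl ether.

Compound list
1 | cardamonin, (E)-1-(2,4-dihydroxy-6-methoxyphenyl)-3-phenylprop-2-en-1-one | COc1cc(O)cc(O)c1C(=O)/C=C/c1ccccc1 | starting material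
2 | tert-butyldimethylsilyl trifluoromethanesulfonate | CC(C)(C)[Si](C)(C)OS(=O)(=O)C(F)(F)F | starting material
3 | (E)-1-[2,4-bis(TBS-oxy)-6-methoxyphenyl]-3-phenylprop-2-en-1-one | COc1cc(O[Si](C)(C)C(C)(C)C)cc(O[Si](C)(C)C(C)(C)C)c1C(=O)/C=C/c1ccccc1 | intermediate
4 | allyl acetoacetate | CC(=O)CC(=O)OCC=C | starting material
5 | prenyl bromide | CC(C)=CCBr | starting material
6 | allyl 7-methyl-3-oxooct-6-enoate | CC(C)=CCCC(=O)CC(=O)OCC=C | intermediate
7 | prop-2-enyl (3S)-5-[2,4-bis(TBS-oxy)-6-methoxyphenyl]-2-(5-methylhex-4-enoyl)-5-oxo-3-phenylpentanoate (C2 epimers) | COc1cc(O[Si](C)(C)C(C)(C)C)cc(O[Si](C)(C)C(C)(C)C)c1C(=O)C[C@H](c1ccccc1)C(C(=O)OCC=C)C(=O)CCC=C(C)C | intermediate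
8 | (3S)-5-[2,4-bis(TBS-oxy)-6-methoxyphenyl]-2-(5-methylhex-4-enoyl)-5-oxo-3-phenylpentanoic acid (C2 epimers) | COc1cc(O[Si](C)(C)C(C)(C)C)cc(O[Si](C)(C)C(C)(C)C)c1C(=O)C[C@H](c1ccccc1)C(C(=O)O)C(=O)CCC=C(C)C | intermediate
9 | (3R)-1-[2,4-bis(TBS-oxy)-6-methoxyphenyl]-9-methyl-3-phenyldec-8-ene-1,5-dione | COc1cc(O[Si](C)(C)C(C)(C)C)cc(O[Si](C)(C)C(C)(C)C)c1C(=O)C[C@H](c1ccccc1)CC(=O)CCC=C(C)C | intermediate
10 | (trimethylsilyl)methylmagnesium chloride | C[Si](C)(C)C[Mg]Cl | starting material
11 | (3R)-1-[2,4-bis(TBS-oxy)-6-methoxyphenyl]-9-methyl-3-phenyl-5-[(trimethylsilyl)methylidene]dec-8-en-1-one (E/Z) | COc1cc(O[Si](C)(C)C(C)(C)C)cc(O[Si](C)(C)C(C)(C)C)c1C(=O)C[C@H](c1ccccc1)CC(CCC=C(C)C)=C[Si](C)(C)C | intermediate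
12 | paraformaldehyde (formaldehyde) | C=O | starting material
13 | (3S)-1-[2,4-bis(TBS-oxy)-6-methoxyphenyl]-9-methyl-2-methylidene-3-phenyl-5-[(trimethylsilyl)methylidene]dec-8-en-1-one (E/Z) | COc1cc(O[Si](C)(C)C(C)(C)C)cc(O[Si](C)(C)C(C)(C)C)c1C(=O)C(=C)[C@H](c1ccccc1)CC(CCC=C(C)C)=C[Si](C)(C)C | intermediate
14 | [2,4-bis(TBS-oxy)-6-methoxyphenyl][(6R)-4-(4-methylpent-3-en-1-yl)-6-phenylcyclohex-3-en-1-yl]methanone (C1 epimers) | COc1cc(O[Si](C)(C)C(C)(C)C)cc(O[Si](C)(C)C(C)(C)C)c1C(=O)C1CC=C(CCC=C(C)C)C[C@H]1c1ccccc1 | intermediate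
15 | [2,4-bis(TBS-oxy)-6-methoxyphenyl][(1R,6R)-4-(4-methylpent-3-en-1-yl)-6-phenylcyclohex-3-en-1-yl]methanone | COc1cc(O[Si](C)(C)C(C)(C)C)cc(O[Si](C)(C)C(C)(C)C)c1C(=O)[C@@H]1CC=C(CCC=C(C)C)C[C@H]1c1ccccc1 | intermediate
16 | (2,4-dihydroxy-6-methoxyphenyl)[(1R,6R)-4-(4-methylpent-3-en-1-yl)-6-phenylcyclohex-3-en-1-yl]methanone | COc1cc(O)cc(O)c1C(=O)[C@@H]1CC=C(CCC=C(C)C)C[C@H]1c1ccccc1 | target

Total step count: 8. Longest linear sequence: 7 steps (1 → 3 → 7 → 9 → 11 → 13 → 15 → 16; step 2 is a one-step side branch).

Steps most likely to fail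

Step 7. The alkenylsilane may be too weak a π-nucleophile for the complexed enone. The E-configured silane may lose a proton instead of silicon, which would scramble the alkene position. The Lewis acid may also strip the ortho silyl ether, after which the phenoxide would add to the enone. The fallback closes the same C2–C3 bond with nickel. From diketone 9, Wittig bromomethylenation (Ph3P+CH2Br Br−, KOtBu, THF) of the dialkyl ketone would give (3R)-5-(bromomethylidene)-1-[2,4-bis(TBS-oxy)-6-methoxyphenyl]-9-methyl-3-phenyldec-8-en-1-one F1 as an E/Z mixture. α-Methylenation as in step 6 would give the bromo enone (3S)-5-(bromomethylidene)-1-[2,4-bis(TBS-oxy)-6-methoxyphenyl]-9-methyl-2-methylidene-3-phenyldec-8-en-1-one F2. Ni(cod)2 (zerovalent nickel), Et3N, MeCN, then aqueous NH4Cl, should effect oxidative addition and intramolecular conjugate addition of the alkenyl–nickel bond to the enone. Only the Z bromide (bromine cis to the ring-forming chain) can close, so at most that fraction of the material is productive. The route is rejoined at ketone mixture 14, which DBU equilibrates to 15.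

Step 5. Chemoselection between the two carbonyl groups may be incomplete, or alkylidene transfer to the enolisable ketone may be slow. The fallback is a Peterson olefination through an organocerium reagent. From 9, (Me3Si)2CHLi with CeCl3 in THF at −78 °C should add to the dialkyl ketone as a weakly basic cerium reagent, and the β-silyl alkoxide should eliminate on warming to give 11 directly (no new compound, F0).

Step 3. Addition to the hindered, electron-rich chalcone may be slow, facial control with an acyclic β-ketoester may be weak, and retro-Michael reversal may erode the enantiomeric purity. The fallback uses the best-established asymmetric Michael donor for chalcones. From 3, dimethyl malonate under bifunctional thiourea catalysis would give dimethyl [(1S)-3-[2,4-bis(TBS-oxy)-6-methoxyphenyl]-3-oxo-1-phenylpropyl]propanedioate F3. Krapcho decarboxylation (LiCl, wet DMSO, heat) would give methyl (3S)-5-[2,4-bis(TBS-oxy)-6-methoxyphenyl]-5-oxo-3-phenylpentanoate F4. Me(MeO)NH·HCl with i-PrMgCl would give the Weinreb amide (3S)-5-[2,4-bis(TBS-oxy)-6-methoxyphenyl]-N-methoxy-N-methyl-5-oxo-3-phenylpentanamide F5. 4-Methylpent-3-enylmagnesium bromide would then give diketone 9, where the route is rejoined; steps 2 and 4 are then not needed.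

Further compounds
F1 | step 7 | (3R)-5-(bromomethylidene)-1-[2,4-bis(TBS-oxy)-6-methoxyphenyl]-9-methyl-3-phenyldec-8-en-1-one (E/Z) | COc1cc(O[Si](C)(C)C(C)(C)C)cc(O[Si](C)(C)C(C)(C)C)c1C(=O)C[C@H](c1ccccc1)CC(CCC=C(C)C)=CBr
F2 | step 7 | (3S)-5-(bromomethylidene)-1-[2,4-bis(TBS-oxy)-6-methoxyphenyl]-9-methyl-2-methylidene-3-phenyldec-8-en-1-one (E/Z) | COc1cc(O[Si](C)(C)C(C)(C)C)cc(O[Si](C)(C)C(C)(C)C)c1C(=O)C(=C)[C@H](c1ccccc1)CC(CCC=C(C)C)=CBr
F0 | step 5 | none | none
F3 | step 3 | dimethyl [(1S)-3-[2,4-bis(TBS-oxy)-6-methoxyphenyl]-3-oxo-1-phenylpropyl]propanedioate | COc1cc(O[Si](C)(C)C(C)(C)C)cc(O[Si](C)(C)C(C)(C)C)c1C(=O)C[C@H](c1ccccc1)C(C(=O)OC)C(=O)OC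
F4 | step 3 | methyl (3S)-5-[2,4-bis(TBS-oxy)-6-methoxyphenyl]-5-oxo-3-phenylpentanoate | COc1cc(O[Si](C)(C)C(C)(C)C)cc(O[Si](C)(C)C(C)(C)C)c1C(=O)C[C@H](c1ccccc1)CC(=O)OC
F5 | step 3 | (3S)-5-[2,4-bis(TBS-oxy)-6-methoxyphenyl]-N-methoxy-N-methyl-5-oxo-3-phenylpentanamide | COc1cc(O[Si](C)(C)C(C)(C)C)cc(O[Si](C)(C)C(C)(C)C)c1C(=O)C[C@H](c1ccccc1)CC(=O)N(C)OC
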